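**Retrosynthetic overview**
1. The target has one ring, the furanone of a 3-acyl tetronic acid. It is closed in the last step and nothing is done after it.
2. Ring closure: the O1–C2 lactone bond (glyceryl O-2 onto a thioester carbonyl) is made directly after the C3–C4 bond (Claisen C-acylation of a 3-oxoacyl thioester by an activated glyceryl unit), in one flask. These are the two bonds, the bond order and the two acyl partners of the tetronate-forming enzyme.
3. Partners: S-tert-butyl (16S)-16-methyl-3-oxooctadecanethioate and (2S)-2,3-bis(silyloxy)propanoyl chloride. The latter comes from L-serine by retentive deamination, which sets C-5.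
4. β-Keto thioester: (S)-14-methylhexadecanoic acid + Meldrum's acid + t-BuSH (a malonyl-type two-carbon extension).
5. Acid: (S)-1-bromo-2-methylbutane (sets C-14′) + 12-bromododecanoic acid by copper-catalysed Grignard coupling.

Assumption: ionised forms (carboxylate, enolate or alkoxide salts) count as the parent compound and get no number of their own; enolisable compounds are drawn in one tautomeric form.

**Step 1**
Reactants: 1 (S)-1-bromo-2-methylbutane; 2 ω-bromolauric acid (12-bromododecanoic acid)
Product: 4 (S)-14-methylhexadecanoic acid, via (S)-2-methylbutylmagnesium bromide 3 (not isolated)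
Conditions: 1, Mg, THF, 40 °C; 2, MeMgCl (1.0 equiv), THF, −20 °C; then 3 (1.4 equiv), Li2CuCl4 (3 mol %), −20 °C → rt; aq. HCl
Reagents that add atoms: none
Why: Tamura–Kochi copper-catalysed sp3–sp3 cross-coupling, in which the primary Grignard reagent 3 displaces the primary bromide of the chloromagnesium carboxylate of 2 while the carboxylate salt stays inert at −20 °C; the (S) centre of 1 is one carbon away from the C–Mg bond, is carried over untouched and becomes C-14′ of the target.

**Step 2**
Reactants: 4 (S)-14-methylhexadecanoic acid; 5 Meldrum's acid (2,2-dimethyl-1,3-dioxane-4,6-dione)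
Product: 7 S-tert-butyl (16S)-16-methyl-3-oxooctadecanethioate, via acyl Meldrum's acid 6 (not isolated)
Conditions: DCC, DMAP (4-dimethylaminopyridine, cat.), CH2Cl2, 0 °C → rt; filter, cold dilute HCl wash, evaporate; then t-BuSH (3 equiv), toluene, 90 °C, sealed vessel
Reagents that add atoms: 2-methylpropane-2-thiol, CC(C)(C)S
Why: Yonemitsu-type DCC/DMAP C-acylation of Meldrum's acid, then thermal retro-hetero-Diels–Alder loss of acetone and CO2 to an acylketene that the thiol traps, giving the synthetic counterpart of the 3-oxoacyl thioester; no stereocentre is involved.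

**Step 3**
Reactants: 8 L-serine
Product: 9 (S)-glyceric acid ((2S)-2,3-dihydroxypropanoic acid)
Conditions: NaNO2 (1.5 equiv), 1 M H2SO4 (0.8 equiv), 0 °C → rt; evaporate below 30 °C, take up in acetone, filter off Na2SO4, use at once
Reagents that add atoms: water, O
Why: Nitrous acid deamination (diazotisation) of an α-amino acid, in which the carboxylate displaces N2 to an α-lactone that water opens, a double inversion with net retention, so L-serine gives the (S)-hydroxy acid and C-5 of the target is set here.

**Step 4**
Reactants: 9 (S)-glyceric acid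
Product: 10 tert-butyldimethylsilyl (2S)-2,3-bis[(tert-butyldimethylsilyl)oxy]propanoate
Conditions: TBSCl (3.6 equiv), imidazole (7.5 equiv), DMF, rt; pentane/cold water
Reagents that add atoms: tert-butyldimethylsilyl chloride (TBSCl), CC(C)(C)[Si](C)(C)Cl
Why: Corey silylation (TBSCl/imidazole) of both hydroxyls and of the carboxyl group, which gives a silyl ester that can be turned into the acid chloride without acid; no bond at the stereocentre is broken.

**Step 5**
Reactants: 10 tert-butyldimethylsilyl (2S)-2,3-bis[(tert-butyldimethylsilyl)oxy]propanoate; 7 S-tert-butyl (16S)-16-methyl-3-oxooctadecanethioate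
Product: 14 (5S)-4-hydroxy-5-(hydroxymethyl)-3-[(14S)-14-methylhexadecanoyl]furan-2(5H)-one (the target), via acid chloride 11 (not isolated), via bis-silyl tricarbonyl thioester 12 (not isolated), via diol tricarbonyl thioester 13 (not isolated)
Conditions: 10, (COCl)2 (1.1 equiv), DMF (cat.), CH2Cl2, 0 °C → rt, evaporate; then 7 (0.9 equiv), MgCl2 (1.0 equiv), pyridine (2.0 equiv), CH2Cl2, 0 °C → rt; cold 0.5 M HCl wash, no purification; then Bu4NF (5 equiv), THF, 0 °C → rt; 1 M HCl
Reagents that add atoms: none
Why: Proposed new method: a one-flask Claisen C-acylation/desilylative lactonization that copies the tetronate synthase (C3–C4 first, then O1–C2), in which the silyl ester gives acid chloride 11 under neutral conditions (Wissner oxalyl chloride/DMF exchange), the magnesium chelate of 7 is C-acylated at C-2 (closest known reaction type: Rathke MgCl2/pyridine acylation of β-keto esters by acid chlorides), and fluoride then frees O-2 as an alkoxide that attacks the thioester carbonyl 5-exo-trig and expels t-BuS− to give the stable tetronate anion (closest known reaction type: base-induced closure of (α-acyloxyacyl)malonates to tetronic acids); C-5 comes unchanged from 10 because no bond to it is made or broken and it never sits next to a free ester enolate.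

**Compound list**
1 | (S)-1-bromo-2-methylbutane | CC[C@H](C)CBr | starting material
2 | 12-bromododecanoic acid | OC(=O)CCCCCCCCCCCBr | starting material
3 | (S)-2-methylbutylmagnesium bromide | CC[C@H](C)C[Mg]Br | intermediate (not isolated)
4 | (S)-14-methylhexadecanoic acid | CC[C@H](C)CCCCCCCCCCCCC(=O)O | intermediate
5 | Meldrum's acid (2,2-dimethyl-1,3-dioxane-4,6-dione) | CC1(C)OC(=O)CC(=O)O1 | starting material
6 | 5-[(14S)-1-hydroxy-14-methylhexadecylidene]-2,2-dimethyl-1,3-dioxane-4,6-dione (acyl Meldrum's acid, enol form) | CC[C@H](C)CCCCCCCCCCCCC(O)=C1C(=O)OC(C)(C)OC1=O | intermediate (not isolated)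
7 | S-tert-butyl (16S)-16-methyl-3-oxooctadecanethioate | CC[C@H](C)CCCCCCCCCCCCC(=O)CC(=O)SC(C)(C)C | intermediate
8 | L-serine | N[C@@H](CO)C(=O)O | starting material
9 | (S)-glyceric acid, (2S)-2,3-dihydroxypropanoic acid | OC[C@H](O)C(=O)O | intermediate
10 | tert-butyldimethylsilyl (2S)-2,3-bis[(tert-butyldimethylsilyl)oxy]propanoate | CC(C)(C)[Si](C)(C)OC[C@H](O[Si](C)(C)C(C)(C)C)C(=O)O[Si](C)(C)C(C)(C)C | intermediate
11 | (2S)-2,3-bis[(tert-butyldimethylsilyl)oxy]propanoyl chloride | CC(C)(C)[Si](C)(C)OC[C@H](O[Si](C)(C)C(C)(C)C)C(Cl)=O | intermediate (not isolated)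
12 | S-tert-butyl (16S)-2-[(2S)-2,3-bis[(tert-butyldimethylsilyl)oxy]propanoyl]-16-methyl-3-oxooctadecanethioate (C-2 enolised, not assigned) | CC[C@H](C)CCCCCCCCCCCCC(=O)C(C(=O)SC(C)(C)C)C(=O)[C@H](CO[Si](C)(C)C(C)(C)C)O[Si](C)(C)C(C)(C)C | intermediate (not isolated)
13 | S-tert-butyl (16S)-2-[(2S)-2,3-dihydroxypropanoyl]-16-methyl-3-oxooctadecanethioate (C-2 enolised, not assigned) | CC[C@H](C)CCCCCCCCCCCCC(=O)C(C(=O)SC(C)(C)C)C(=O)[C@H](CO)O | intermediate (not isolated)
14 | (5S)-4-hydroxy-5-(hydroxymethyl)-3-[(14S)-14-methylhexadecanoyl]furan-2(5H)-one | CC[C@H](C)CCCCCCCCCCCCC(=O)C1=C(O)[C@H](CO)OC1=O | target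

**Step count and risks**
Total step count: 5. Longest linear sequence: 3 steps (1, 2, 5; the serine branch 3, 4, 5 is equally long).

Most likely to fail: step 5. Three things can go wrong.
- The hindered α-silyloxy acid chloride may acylate the enolate on oxygen instead of carbon.
- O-3 may close the six-membered lactone instead of O-2 closing the furanone.
- Attack on the S-tert-butyl thioester may be slow.

Acid must be avoided while the diol is free, because acid would send O-2 onto the chain ketone and dehydrate to a 3(2H)-furanone; this is why the ring is closed under fluoride. The fallback reverses the order of the two ring bonds (O-acylation first, then Dieckmann closure). It sets out from 7 and 9 and comes back at 14. Compound 9 is esterified (MeOH, cat. HCl) to methyl (2S)-2,3-dihydroxypropanoate F1. Its primary hydroxyl is silylated (TBSCl 1.05 equiv, imidazole, CH2Cl2, −20 °C) to give methyl (2S)-3-[(tert-butyldimethylsilyl)oxy]-2-hydroxypropanoate F2. AgOCOCF3 in THF then activates thioester 7 and transfers the 3-oxoacyl group to the free secondary hydroxyl of F2, giving (2S)-3-[(tert-butyldimethylsilyl)oxy]-1-methoxy-1-oxopropan-2-yl (16S)-16-methyl-3-oxooctadecanoate F3. Bu4NF in THF closes the ring by Dieckmann condensation onto the methyl ester and removes the silyl ether in the same operation to give 14.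

Second: step 3. Free glyceric acid is hard to get out of water and forms oligoesters when concentrated, which would spoil step 4. The fallback makes 9 by unmasking a distillable purchased derivative instead of by deamination. Step 3 opens its branch, so the only numbered compound before it is 8, which this fallback replaces; it comes back at 9. Purchased methyl (4S)-2,2-dimethyl-1,3-dioxolane-4-carboxylate (CC1(C)OC[C@H](O1)C(=O)OC) is saponified (KOH, MeOH, 0 °C) to potassium (4S)-2,2-dimethyl-1,3-dioxolane-4-carboxylate F4. A sulfonic acid resin (H+ form) in water at rt then removes the potassium ion and the acetonide, and filtration and freeze-drying leave salt-free 9.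

Third: step 1. The chloromagnesium carboxylate of 2 is poorly soluble and may couple slowly, so that 3 is lost to homocoupling and reduction. The fallback builds the β-keto thioester by alkylation instead of through the acid. It sets out from 3 and comes back at 7, so steps 1 and 2 are both replaced. Compound 3 is coupled (Li2CuCl4 cat., THF, −10 °C) with purchased 1,10-dibromodecane (BrCCCCCCCCCCBr, 3 equiv, excess distilled off) to give (S)-1-bromo-12-methyltetradecane F5. F5 alkylates the terminal carbon of the dianion of purchased S-tert-butyl 3-oxobutanethioate (CC(=O)CC(=O)SC(C)(C)C; NaH then n-BuLi, THF/DMPU, 0 °C → rt; Weiler dianion alkylation) to give 7.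

**Further compounds**
F1 | step 5 | methyl (2S)-2,3-dihydroxypropanoate | OC[C@H](O)C(=O)OC
F2 | step 5 | methyl (2S)-3-[(tert-butyldimethylsilyl)oxy]-2-hydroxypropanoate | CC(C)(C)[Si](C)(C)OC[C@H](O)C(=O)OC
F3 | step 5 | (2S)-3-[(tert-butyldimethylsilyl)oxy]-1-methoxy-1-oxopropan-2-yl (16S)-16-methyl-3-oxooctadecanoate | CC[C@H](C)CCCCCCCCCCCCC(=O)CC(=O)O[C@@H](CO[Si](C)(C)C(C)(C)C)C(=O)OC
F4 | step 3 | potassium (4S)-2,2-dimethyl-1,3-dioxolane-4-carboxylate | CC1(C)OC[C@H](O1)C(=O)[O-].[K+]
F5 | step 1 | (S)-1-bromo-12-methyltetradecane | CC[C@H](C)CCCCCCCCCCCBr
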